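**Retrosynthetic overview**
1. Target 19 ⇐ acid-mediated trans-diaxial opening of the 3α,4α-epoxide 17 ⇐ α-face epoxidation of the Δ3-alkene 16.
2. 16 (H-5α, trans-decalin) ⇐ reductive 1,3-transposition of the allylic alcohol 13 ⇐ 1,2-reduction of the 6β-benzoyloxy enone 12.
3. 12 ⇐ γ-hydroxylation at C6 of eudesm-4-en-3-one 9 through its dienol acetate ⇐ (+)-α-cyperone 8 by hydrogenation of the isopropenyl group.
4. 8 ⇐ aldol condensation closing ring A ⇐ 1,5-diketone 6 ⇐ key C1–C10 bond by auxiliary-controlled intermolecular Michael addition of the (+)-dihydrocarvone imine 3 to ethyl vinyl ketone 4.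
5. Ring order: ring B is bought as dihydrocarvone; ring A is built on it by Michael addition, then aldol cyclisation.

Assumption: eudesmane numbering and α/β descriptors are used (β = face of the C10 methyl); read this way the SMILES is 6β-benzoyloxy-7β-isopropyl-5αH-eudesmane-3α,4β-diol, and commercial (+)-dihydrocarvone is taken as the 5R material containing both C2 epimers.

**Route**

Step 1
Reactants: 1 (+)-dihydrocarvone; 2 (R)-(+)-1-phenylethylamine
Product: 3 (5R)-2-methyl-5-(prop-1-en-2-yl)-N-[(1R)-1-phenylethyl]cyclohexan-1-imine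
Conditions: TsOH (cat.), toluene, reflux, Dean–Stark; used crude
Reagents that add atoms: none
Why: Acid-catalysed imine formation with azeotropic removal of water is driven to completion, and the C2 epimer mixture of 1 converges because C2 becomes the enamine carbon in the next step while C5 (R) is untouched.

Step 2
Reactants: 3 imine; 4 ethyl vinyl ketone
Product: 6 (2S,5R)-2-methyl-2-(3-oxopentyl)-5-(prop-1-en-2-yl)cyclohexan-1-one, via Michael-adduct imine 5 (not isolated)
Conditions: 4 (1.3 equiv), THF, 40 °C, 3 d; then 10% aq. AcOH, rt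
Reagents that add atoms: water, O
Why: d'Angelo asymmetric Michael addition, in which the more substituted secondary enamine tautomer of 3 adds to 4 on the face anti to the phenyl group of the (R)-auxiliary and so sets the quaternary centre (future C10, methyl cis to isopropenyl), after which mild acid hydrolysis frees the 1,5-diketone and the auxiliary.

Step 3
Reactants: 6 diketone
Product: 8 (+)-α-cyperone (eudesma-4,11-dien-3-one; 7β-isopropenyl; 10β-methyl), via ketol 7 (not isolated)
Conditions: NaOMe, MeOH, rt then reflux; chromatography removes the minor C10 epimer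
Reagents that add atoms: none
Why: Intramolecular aldol condensation (second half of the Robinson annulation), in which only the six-membered ketol from the ethyl-ketone α-CH2 and the ring carbonyl can dehydrate to a conjugated enone, so ring A closes as the 4-methyl-Δ4-3-ketone without touching C7 or the quaternary C10.

Step 4
Reactants: 8 (+)-α-cyperone
Product: 9 eudesm-4-en-3-one (11,12-dihydro-α-cyperone; 7β-isopropyl; 10β-methyl)
Conditions: H2 (1 atm), RhCl(PPh3)3 (5 mol%), benzene, rt
Reagents that add atoms: none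
Why: Homogeneous hydrogenation with RhCl(PPh3)3 reduces the unhindered 1,1-disubstituted alkene and leaves the tetrasubstituted conjugated enone alone, and no stereocentre is formed or disturbed.

Step 5
Reactants: 9 eudesm-4-en-3-one
Product: 10 3-acetoxyeudesma-3,5-diene
Conditions: isopropenyl acetate, TsOH (cat.), reflux with slow distillation of acetone
Reagents that add atoms: isopropenyl acetate, CC(=C)OC(C)=O
Why: Acid-catalysed enol acetylation under thermodynamic control gives the heteroannular 3,5-dienyl acetate (the extended enol of a Δ4-3-ketone), which turns C6 into the nucleophilic γ-terminus.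

Step 6
Reactants: 10 dienol acetate
Product: 11 6β-hydroxyeudesm-4-en-3-one
Conditions: mCPBA (1.1 equiv), 1,4-dioxane/H2O 9:1, 0 °C to rt
Reagents that add atoms: mCPBA, OOC(=O)c1cccc(Cl)c1
Why: Vinylogous Rubottom-type peracid oxidation, in which the deactivated enol-acetate double bond is spared and oxygen is taken up at the γ-carbon C6 from the β face (axial attack, and a 6α-substituent would suffer A(1,3) strain with the C4 methyl), loss of the acetyl group then returning the conjugated enone.

Step 7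
Reactants: 11 6β-hydroxy enone
Product: 12 6β-benzoyloxyeudesm-4-en-3-one
Conditions: BzCl, pyridine, DMAP (cat.), CH2Cl2, 0 °C to 40 °C
Reagents that add atoms: benzoyl chloride, O=C(Cl)c1ccccc1
Why: DMAP-catalysed O-acylation of the only hydroxyl group with an acid chloride, with C6 keeping its configuration because the C–O bond is not broken.

Step 8
Reactants: 12 benzoyloxy enone
Product: 13 6β-benzoyloxyeudesm-4-en-3β-ol
Conditions: NaBH4, CeCl3·7H2O, MeOH/CH2Cl2, −40 °C
Reagents that add atoms: none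
Why: Luche reduction gives clean 1,2-reduction of the enone with hydride adding to C3 axially from the α face, so the pseudo-equatorial 3β-allylic alcohol forms as with steroidal Δ4-3-ketones, and the benzoate is inert at this temperature.

Step 9
Reactants: 13 allylic alcohol
Product: 16 6β-benzoyloxy-5αH-eudesm-3-ene, via sulfonylhydrazine adduct 14 (not isolated), via allylic diazene 15 (not isolated)
Conditions: 2-nitrobenzenesulfonylhydrazide (NBSH), PPh3, DEAD, THF, −30 °C, 2 h; then rt
Reagents that add atoms: none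
Why: Myers reductive allylic transposition, in which Mitsunobu displacement by NBSH inverts C3 (nitrogen on the α face), loss of 2-nitrobenzenesulfinic acid gives the allylic diazene, and its retro-ene loss of N2 delivers hydrogen suprafacially to C5 on the α face, setting the trans ring fusion and moving the double bond to C3=C4.

Step 10
Reactants: 16 Δ3-alkene
Product: 17 6β-benzoyloxy-3α,4α-epoxy-5αH-eudesmane
Conditions: mCPBA, NaHCO3 (solid buffer), CH2Cl2, 0 °C; used without chromatography
Reagents that add atoms: mCPBA, OOC(=O)c1cccc(Cl)c1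
Why: Prilezhaev epoxidation of the only alkene occurs from the α face because the β face of C3=C4 is screened by the axial C10 methyl and the axial 6β-benzoate, both 1,3-related to C4.

Step 11
Reactants: 17 epoxide
Product: 19 6β-benzoyloxy-7β-isopropyl-5αH-eudesmane-3α,4β-diol (target), via dioxanylium ion 18 (not isolated)
Conditions: HClO4 (0.5 M aq., 0.3 equiv), THF/H2O 4:1, 0 °C to rt
Reagents that add atoms: water, O
Why: Acid-catalysed trans-diaxial (Fürst–Plattner) epoxide opening at the tertiary C4 from the β face, assisted by the syn-axial 6β-benzoate through the 2-phenyl-1,3-dioxan-2-ylium ion 18, whose hydrolysis under equilibrating acid leaves the acyl group on the secondary O6 and gives the 3α-OH (the former epoxide oxygen) and the axial 4β-OH.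

**Compound list**
1 | (+)-dihydrocarvone, (5R)-2-methyl-5-(prop-1-en-2-yl)cyclohexan-1-one (C2 epimer mixture) | CC(=C)[C@@H]1CCC(C)C(=O)C1 | starting material
2 | (R)-(+)-1-phenylethylamine | C[C@@H](N)c1ccccc1 | starting material
3 | (5R)-2-methyl-5-(prop-1-en-2-yl)-N-[(1R)-1-phenylethyl]cyclohexan-1-imine | CC(=C)[C@@H]1CCC(C)C(=N[C@H](C)c2ccccc2)C1 | intermediate
4 | ethyl vinyl ketone (pent-1-en-3-one) | C=CC(=O)CC | starting material
5 | (2S,5R)-2-methyl-2-(3-oxopentyl)-5-(prop-1-en-2-yl)-N-[(1R)-1-phenylethyl]cyclohexan-1-imine | CC(=C)[C@@H]1CC[C@@](C)(CCC(=O)CC)C(=N[C@H](C)c2ccccc2)C1 | intermediate (not isolated)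
6 | (2S,5R)-2-methyl-2-(3-oxopentyl)-5-(prop-1-en-2-yl)cyclohexan-1-one | CC(=C)[C@@H]1CC[C@@](C)(CCC(=O)CC)C(=O)C1 | intermediate
7 | 5-hydroxyeudesm-11-en-3-one (ketol, epimer mixture at C4 and C5; 7β-isopropenyl, 10β-methyl) | CC(=C)[C@@H]1CC[C@@]2(C)CCC(=O)C(C)C2(O)C1 | intermediate (not isolated)
8 | (+)-α-cyperone, (4aS,7R)-1,4a-dimethyl-7-(prop-1-en-2-yl)-4,4a,5,6,7,8-hexahydronaphthalen-2(3H)-one | CC(=C)[C@@H]1CC[C@@]2(C)CCC(=O)C(C)=C2C1 | intermediate
9 | eudesm-4-en-3-one, (4aS,7R)-1,4a-dimethyl-7-(propan-2-yl)-4,4a,5,6,7,8-hexahydronaphthalen-2(3H)-one | CC(C)[C@@H]1CC[C@@]2(C)CCC(=O)C(C)=C2C1 | intermediate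
10 | 3-acetoxyeudesma-3,5-diene (7β-isopropyl, 10β-methyl) | CC(C)[C@@H]1CC[C@@]2(C)CCC(OC(C)=O)=C(C)C2=C1 | intermediate
11 | 6β-hydroxyeudesm-4-en-3-one | CC(C)[C@@H]1CC[C@@]2(C)CCC(=O)C(C)=C2[C@@H]1O | intermediate
12 | 6β-benzoyloxyeudesm-4-en-3-one | CC(C)[C@@H]1CC[C@@]2(C)CCC(=O)C(C)=C2[C@@H]1OC(=O)c1ccccc1 | intermediate
13 | 6β-benzoyloxyeudesm-4-en-3β-ol | CC(C)[C@@H]1CC[C@@]2(C)CC[C@H](O)C(C)=C2[C@@H]1OC(=O)c1ccccc1 | intermediate
14 | N-(6β-benzoyloxyeudesm-4-en-3α-yl)-N-(2-nitrophenylsulfonyl)hydrazine | CC(C)[C@@H]1CC[C@@]2(C)CC[C@@H](N(N)S(=O)(=O)c3ccccc3[N+](=O)[O-])C(C)=C2[C@@H]1OC(=O)c1ccccc1 | intermediate (not isolated)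
15 | (6β-benzoyloxyeudesm-4-en-3α-yl)diazene | CC(C)[C@@H]1CC[C@@]2(C)CC[C@@H](N=N)C(C)=C2[C@@H]1OC(=O)c1ccccc1 | intermediate (not isolated)
16 | 6β-benzoyloxy-5αH-eudesm-3-ene | CC(C)[C@@H]1CC[C@@]2(C)CCC=C(C)[C@@H]2[C@@H]1OC(=O)c1ccccc1 | intermediate
17 | 6β-benzoyloxy-3α,4α-epoxy-5αH-eudesmane | CC(C)[C@@H]1CC[C@@]2(C)CC[C@H]3O[C@@]3(C)[C@@H]2[C@@H]1OC(=O)c1ccccc1 | intermediate
18 | 3α-hydroxy-5αH-eudesmane-4β,6β-diyl 2-phenyl-1,3-dioxan-2-ylium ion (perchlorate counter-ion) | CC(C)[C@@H]1CC[C@@]2(C)CC[C@@H](O)[C@]3(C)OC(c4ccccc4)=[O+][C@H]1[C@H]23 | intermediate (not isolated)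
19 | 6β-benzoyloxy-7β-isopropyl-5αH-eudesmane-3α,4β-diol (CNP0187831.1) | CC(C)[C@@H]1CC[C@@]2(C)CC[C@@H](O)[C@](C)(O)[C@@H]2[C@@H]1OC(=O)c1ccccc1 | target

**Totals**
Total steps: 11. Longest linear sequence: 11 steps (from 1; compounds 2 and 4 are bought).

**Steps most likely to fail, with fallbacks**

Step 6 (γ-hydroxylation). The peracid may attack C4 instead of C6, or give 6α/6β mixtures. The fallback brings in the C6 oxygen by allylic C–H oxidation; it sets out from 9 and comes back at 13. Luche reduction of 9 (NaBH4, CeCl3·7H2O, MeOH) gives eudesm-4-en-3β-ol F1. Silylation (TBSCl, imidazole, DMF) gives 3β-(tert-butyldimethylsilyloxy)eudesm-4-ene F2. Oxidation of the only allylic methylene, C6, with CrO3 and 3,5-dimethylpyrazole in CH2Cl2 at −20 °C gives 3β-(tert-butyldimethylsilyloxy)eudesm-4-en-6-one F3. A second Luche reduction, with hydride entering from the α face because the β face is blocked by the C10 methyl, gives 3β-(tert-butyldimethylsilyloxy)eudesm-4-en-6β-ol F4. Benzoylation (BzCl, DMAP, pyridine) gives 6β-benzoyloxy-3β-(tert-butyldimethylsilyloxy)eudesm-4-ene F5, and HF·pyridine in THF removes the silyl group to give 13.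

Step 9 (reductive transposition). The Mitsunobu displacement at the hindered allylic C3 may be slow or give dienes by elimination. The fallback sets out from 13 and comes back at 16. Formylation (acetic formic anhydride, pyridine, 0 °C) gives 6β-benzoyloxyeudesm-4-en-3β-yl formate F6. Treatment with Pd(OAc)2 and PBu3 in refluxing dioxane (Tsuji–Mandai formate hydrogenolysis) then gives 16. Zerovalent palladium formed in the flask ionises the 3β-formate with inversion, so the metal sits on the α face; loss of CO2 leaves a palladium hydride, which passes hydrogen to the more substituted allyl terminus C5 on the α face. The result is the same H-5α alkene.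

Step 11 (epoxide opening). The benzoyl group may end partly on O4, or be hard to separate from its isomer. The fallback sets out from 17 and comes back at 19. The epoxide is opened as in step 11, and the crude mixture of 19 and its acyl-shifted isomer 4β-benzoyloxy-5αH-eudesmane-3α,6β-diol F7 is not separated. Saponification (NaOH, MeOH/H2O, 60 °C) gives 5αH-eudesmane-3α,4β,6β-triol F8. The less hindered secondary 3α-hydroxyl is silylated (TESCl, imidazole, CH2Cl2, 0 °C) to give 3α-(triethylsilyloxy)-5αH-eudesmane-4β,6β-diol F9. The remaining secondary 6β-hydroxyl is benzoylated (BzCl, DMAP, pyridine, 50 °C; the tertiary 4β-OH does not react) to give 6β-benzoyloxy-3α-(triethylsilyloxy)-5αH-eudesman-4β-ol F10. HF·pyridine in THF then removes the silyl ether to give 19.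

**Further compounds**
F1 | step 6 | eudesm-4-en-3β-ol | CC(C)[C@@H]1CC[C@@]2(C)CC[C@H](O)C(C)=C2C1
F2 | step 6 | 3β-(tert-butyldimethylsilyloxy)eudesm-4-ene | CC(C)[C@@H]1CC[C@@]2(C)CC[C@H](O[Si](C)(C)C(C)(C)C)C(C)=C2C1
F3 | step 6 | 3β-(tert-butyldimethylsilyloxy)eudesm-4-en-6-one | CC(C)[C@@H]1CC[C@@]2(C)CC[C@H](O[Si](C)(C)C(C)(C)C)C(C)=C2C1=O
F4 | step 6 | 3β-(tert-butyldimethylsilyloxy)eudesm-4-en-6β-ol | CC(C)[C@@H]1CC[C@@]2(C)CC[C@H](O[Si](C)(C)C(C)(C)C)C(C)=C2[C@@H]1O
F5 | step 6 | 6β-benzoyloxy-3β-(tert-butyldimethylsilyloxy)eudesm-4-ene | CC(C)[C@@H]1CC[C@@]2(C)CC[C@H](O[Si](C)(C)C(C)(C)C)C(C)=C2[C@@H]1OC(=O)c1ccccc1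
F6 | step 9 | 6β-benzoyloxyeudesm-4-en-3β-yl formate | CC(C)[C@@H]1CC[C@@]2(C)CC[C@H](OC=O)C(C)=C2[C@@H]1OC(=O)c1ccccc1
F7 | step 11 | 4β-benzoyloxy-5αH-eudesmane-3α,6β-diol | CC(C)[C@@H]1CC[C@@]2(C)CC[C@@H](O)[C@](C)(OC(=O)c3ccccc3)[C@@H]2[C@@H]1O
F8 | step 11 | 5αH-eudesmane-3α,4β,6β-triol | CC(C)[C@@H]1CC[C@@]2(C)CC[C@@H](O)[C@](C)(O)[C@@H]2[C@@H]1O
F9 | step 11 | 3α-(triethylsilyloxy)-5αH-eudesmane-4β,6β-diol | CC(C)[C@@H]1CC[C@@]2(C)CC[C@@H](O[Si](CC)(CC)CC)[C@](C)(O)[C@@H]2[C@@H]1O
F10 | step 11 | 6β-benzoyloxy-3α-(triethylsilyloxy)-5αH-eudesman-4β-ol | CC(C)[C@@H]1CC[C@@]2(C)CC[C@@H](O[Si](CC)(CC)CC)[C@](C)(O)[C@@H]2[C@@H]1OC(=O)c1ccccc1
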